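**Conventions.** Flavonoid numbering is used (O1, C2, C3, C4, C4a, C5–C8, C8a; ring B carries primed locants). MOM = methoxymethyl. Ar = 2-{[4-(methoxymethoxy)phenyl]methoxy}-4,6-bis(methoxymethoxy)-5-(2-methylbut-3-en-2-yl)phenyl, the aryl group of ketone 10.

## Analysis of the target

The target is a 2,3-dihydroflavonol, a 2-aryl-3-hydroxychroman-4-one. Ring A (C4a–C8a) is a phloroglucinol unit, ring C is the dihydropyranone (O1, C2, C3, C4), and ring B is a 4-hydroxyphenyl group on C2. There are two adjacent stereocentres, C2 and C3, both R, with the aryl group and the hydroxyl trans and diequatorial on the half-chair of ring C; this is also the more stable relative configuration. C6 carries a 2-methylbut-3-en-2-yl group, a quaternary carbon between the C5 and C7 oxygens, which makes ring A hexasubstituted. Sensitive points are the C3 hydroxy ketone (epimerisation through the enol, dehydrogenation to the flavonol, base-induced opening of ring C at O1–C2), the benzylic ether carbon C2, which can ionise once the 4'-hydroxyl is free, and the vinyl group next to two phenols, which excludes hydrogenolysis and strong acid. The difficulties are the regiochemistry on ring A (C6 and not C8; O1 told apart from the C5 oxygen) and the absolute configuration of two centres that can both equilibrate. The strategy rests on one feature: C2 is at once an ether carbon of O1 and a benzylic carbon of ring B with a para oxygen (O4'). A cation at C2 is therefore doubly stabilised and can be made from the CH2 group of a 4-alkoxybenzyl aryl ether, while C3 and C4 are supplied as the enol derivative of an aryl ketone ortho to O1.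

## Retrosynthetic reasoning

**From 18 back to 16 (protecting groups).** The three O–CH2 acetal bonds are cut last (17) and the C3 ester bond before that (16). In this order the only base treatment takes place while O4' is still capped, so C2 cannot ionise. The only acid treatment is one that a monosubstituted alkene should tolerate. The phenols stay masked up to this point because free phenols would not survive the oxidant of the key step.

**From 16 to 15 (C2–C3).** The bond between the two stereocentres is cut, which opens ring C. C2 becomes a benzylic CH2 group and C3–C4 an enediol diester, so 15 is achiral and has no labile centre. Cutting O1–C2 instead would call for a stereodefined benzylic leaving group or for a conjugate addition with no facial bias. Cutting C3–C4 would put an enolisable stereocentre at C2 into the open-chain precursor. In the forward direction a quinone oxidant has to take a hydride from the CH2 group, and the tethered enol ester has to add to the cation at C2 inside an ion pair with a chiral phosphate. The ring, the C–C bond and both centres then arise together. Both oxygens of the C3–C4 unit carry the same acyl group, so that the aryl group on C4 and the ring size decide which carbon attacks, not a difference in donor strength.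

**From 15 to 10 (enol ester and alpha-oxygen).** The O-acyl bond at C4 is cut to give the acetoxy ketone 14. The C3–O bond is then cut to give methyl ketone 10, by way of alcohol 13 and the silicon intermediates 11 and 12. Introducing the alpha-oxygen after all phenol alkylations keeps a base-sensitive acyloxy ketone out of the carbonate and hydride steps. It also makes the commercial methyl ketone 1 the source of C3 and C4. The forward steps need an enolisation with only one possible site and an oxidant that prefers an enol ether to the vinyl group.

**From 10 to 5 and 8 (O1–CH2 and the C5 oxygen).** The benzylic C–O bond at O1 and the acetal at O5 are cut. The benzyl group is both the tag that tells O1 from O5 and the carrier of C2 and ring B. The three phenols of 4 should react in the order non-chelated 4-OH, unhindered chelated OH, hindered chelated OH. This is the order the route needs (5, then 9, then 10), so no protecting group has to be moved. Bromide 8 goes back through a C–Br and an O–CH2 disconnection to 7 and 6.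

**From 5 to 1 and 2 (the quaternary carbon).** The bond from C6 to the quaternary carbon is cut along a [3,3] pathway, which leads to ether 3 of the para oxygen; the O–allyl bond then leads to 1 and 2. Running this on the mirror-symmetric ketone has three advantages:
- The two ortho positions are equivalent, so C6 against C8 is not yet a question.
- The acetyl group sits in the para position, which closes the para migration to which such ethers are prone.
- The acyl group is already in place, so no Lewis-acid acylation is needed on a phenol that carries an acid-sensitive tert-allyl group.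

The rearrangement has to stop at phenol 4, without addition of the flanking hydroxyl groups to the new vinyl group.

## Alternatives that were turned down

**Alternative 1:** The two C–C bonds at the quaternary carbon are disconnected, so that the side chain comes from an acetyl group. In the key step a methyl Grignard reagent adds to the ketone of tert-butyl 2-acetyl-5-(allyloxy)-3-(methoxymethoxy)phenyl carbonate A2. The alkoxide takes over the carbonate group, elimination gives an ortho-quinone methide, and a vinyl Grignard reagent adds 1,4 to give 5-(allyloxy)-3-(methoxymethoxy)-2-(2-methylbut-3-en-2-yl)phenol A1.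
- For: the position of the side chain is fixed by the position of the acetyl group, with no sigmatropic ambiguity and no heating. On this point it is stronger than the chosen route, which relies on a Claisen rearrangement.
- Against: the only acyl group on ring A is used up. The C4 carbonyl carbon must then be introduced onto A1, which has two free ring positions, a MOM ether and an acid-sensitive tert-allyl group next to a free phenol. A beta,beta-disubstituted quinone methide can also tautomerise to an isopropenyl phenol before the hindered addition takes place.
- Comparison: the key step closes no ring and sets no stereocentre, so ring C and both centres remain to be made by a long sequence. The chosen strategy keeps the carbonyl group, installs the side chain on a commercial ketone and spends its key step on the ring and the stereocentres.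

**Alternative 2:** Ring A is disconnected at C4a–C5 and built last on a preformed ring C. A magnesium alkoxide in methanol converts methyl 4-[(2R,3R)-3-[(tert-butyldimethylsilyl)oxy]-2-{4-[(tert-butyldimethylsilyl)oxy]phenyl}-4-oxo-3,4-dihydro-2H-pyran-6-yl]-2-(2-methylbut-3-en-2-yl)-3-oxobutanoate A4 into its extended enolate. C4a attacks the ester carbon, and tautomerisation gives the 3,4'-bis-O-silyl derivative of the target A3.
- For: the stereocentres can be set early on a small dihydropyranone by established asymmetric methods. Ring A appears with free 5- and 7-hydroxyl groups and the side chain in place, so there is no phenol differentiation and no rearrangement. It is stronger than the chosen route in regiocontrol on ring A and in avoiding an unprecedented asymmetric step.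
- Against: under base, A4 has an acidic C3–H next to the ring carbonyl and a leaving group (O1) beta to it. Epimerisation at C3 and opening at O1–C2 compete with formation of the extended enolate. The ester carbon to be attacked is next to a CH that bears a tert-alkyl group, so the closure is hindered, and O-cyclisation is a competitor. A4 itself requires a long linear synthesis.
- Comparison: the chosen strategy starts from a finished aromatic ring and keeps both stereocentres out of every basic step before they are formed.

**Alternative 3:** Ring C is disconnected at C3–C4. A chiral triazolylidene carbene with an amine base converts the ring A aldehyde of 2-{1-[4-(methoxymethoxy)phenyl]-2-oxoethoxy}-4,6-bis(methoxymethoxy)-5-(2-methylbut-3-en-2-yl)benzaldehyde A6 into an acyl anion equivalent. This adds to the tethered aldehyde and gives the 5,7,4'-tris-O-MOM derivative of the target A5, which is identical with 17.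
- For: it uses the best-developed class of asymmetric acyl-anion catalysis and gives the free 3-hydroxy ketone directly. If the C2 centre of A6 racemises quickly, a dynamic kinetic resolution could set both centres. It is stronger than the chosen route in precedent for enantiocontrol, and it saves the ester cleavage.
- Against: the ring A aldehyde, flanked by two ortho oxygens and electron-rich, is the poorer acyl-anion donor, and the aliphatic aldehyde is the better one, which would give the isomeric 4-hydroxy-3-ketone. A6 contains an alpha-aryl, alpha-aryloxy aldehyde, which is configurationally unstable and awkward to prepare. The product acyloin can equilibrate through its enediol under the amine base.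
- Comparison: the chosen strategy has a robust achiral precursor, and its chemo- and regioselectivity are fixed by structure (one hydride donor, one feasible ring size). The price is an unproven enantioselective step.

Key step: step 11

**Assumption:** which enantiomer of the binaphthyl phosphate leads to (2R) cannot be derived reliably from a model of the ion pair; the route is written for the (R)-configured salt, and the (S)-configured salt is used in its place if that is the matched one.

## Route

Step 1
Reactants: 1 2,4,6-trihydroxyacetophenone; 2 prenyl bromide (1-bromo-3-methylbut-2-ene)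
Product: 3 1-[2,6-dihydroxy-4-(3-methylbut-2-en-1-yloxy)phenyl]ethanone
Conditions: 2 (1.05 equiv), K2CO3 (1.1 equiv), acetone, 0 °C to rt
Reagents that add atoms: none
Why: Williamson etherification; the 4-OH is para to the acetyl group and is the only phenol not hydrogen-bonded to it, so it is the most acidic and should be alkylated first. One equivalent of a mild base in acetone favours O- over C-alkylation.

Step 2
Reactants: 3 prenyl ether
Product: 4 1-[2,4,6-trihydroxy-3-(2-methylbut-3-en-2-yl)phenyl]ethanone
Conditions: Eu(fod)3 [tris(6,6,7,7,8,8,8-heptafluoro-2,2-dimethyloctane-3,5-dionato)europium] (10 mol%), CHCl3, 60 °C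
Reagents that add atoms: none
Why: Aromatic Claisen rearrangement; the [3,3] shift delivers the allyl unit with allylic inversion to an ortho carbon and creates the quaternary centre. The two ortho positions of 3 are equivalent and the para position is blocked by the acetyl group, so neither a regioisomer nor a para-migration product can form. The lanthanide catalyst should allow a temperature well below that at which ortho-(1,1-dimethylallyl)phenols add to their own vinyl group.

Step 3
Reactants: 4 triphenol
Product: 5 1-[2,6-dihydroxy-4-(methoxymethoxy)-3-(2-methylbut-3-en-2-yl)phenyl]ethanone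
Conditions: MOMCl (1.1 equiv), i-Pr2NEt (1.5 equiv), CH2Cl2, 0 °C
Reagents that add atoms: chloromethyl methyl ether, COCCl
Why: MOM protection; of the three phenols only the 4-OH is free of a hydrogen bond to the ketone and it is the most acidic, so one equivalent of the reagent should alkylate it first. The neighbouring quaternary carbon slows but should not block this small, highly reactive electrophile.

Step 4
Reactants: 6 4-hydroxybenzyl alcohol
Product: 7 [4-(methoxymethoxy)phenyl]methanol
Conditions: MOMCl (1.1 equiv), K2CO3 (1.2 equiv), acetone, rt
Reagents that add atoms: chloromethyl methyl ether, COCCl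
Why: Carbonate deprotonates only the phenol, so the MOM group should go to the phenolic oxygen and leave the benzylic alcohol free.

Step 5
Reactants: 7 benzylic alcohol
Product: 8 1-(bromomethyl)-4-(methoxymethoxy)benzene
Conditions: CBr4, PPh3, CH2Cl2, 0 °C; used at once
Reagents that add atoms: carbon tetrabromide, BrC(Br)(Br)Br
Why: Appel reaction; bromide displaces the alkoxyphosphonium group at a primary benzylic carbon under neutral conditions, which the acid-labile MOM ether tolerates. The reactive bromide is not stored.

Step 6
Reactants: 5 diphenol; 8 benzylic bromide
Product: 9 1-[2-hydroxy-6-{[4-(methoxymethoxy)phenyl]methoxy}-4-(methoxymethoxy)-3-(2-methylbut-3-en-2-yl)phenyl]ethanone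
Conditions: 8 (1.05 equiv), K2CO3 (1.2 equiv), DMF, 0 °C to rt
Reagents that add atoms: none
Why: Williamson etherification; both remaining phenols are chelated, but the one at C2 lies between the quaternary carbon and the acyl group, so SN2 attack on the bromide should come from the unhindered C6 oxygen. The second phenol, now fully chelated and shielded, should not follow. This step decides which oxygen becomes O1.

Step 7
Reactants: 9 monophenol
Product: 10 1-[2-{[4-(methoxymethoxy)phenyl]methoxy}-4,6-bis(methoxymethoxy)-5-(2-methylbut-3-en-2-yl)phenyl]ethanone
Conditions: NaH (1.2 equiv), DMF, 0 °C; then MOMCl (1.3 equiv)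
Reagents that add atoms: chloromethyl methyl ether, COCCl
Why: MOM protection of a hindered, hydrogen-bonded phenol through its sodium salt; the phenol is far more acidic than the methyl ketone, so enolate chemistry should not interfere.

Step 8
Reactants: 10 methyl ketone
Product: 13 1-Ar-2-hydroxyethanone, via silyl enol ether 11 (not isolated), via silyloxy ketone 12 (not isolated)
Conditions: LiN(SiMe3)2 (1.2 equiv), TMSCl (1.5 equiv), THF, −78 °C; crude 11, mCPBA (1.05 equiv), CH2Cl2, −20 °C; then citric acid (cat.), MeOH, 0 °C
Reagents that add atoms: 3-chloroperoxybenzoic acid, OOC(=O)c1cccc(Cl)c1; chlorotrimethylsilane, C[Si](C)(C)Cl (its atoms stay in 11 and 12 only)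
Why: Rubottom oxidation; kinetic enolisation with silylation in the flask gives the terminal silyl enol ether 11, whose electron-rich double bond should be epoxidised much faster than the monosubstituted vinyl group or the arenes. The silyloxy epoxide opens with silyl shift to 12, and mild acidic methanolysis frees the primary alcohol.

Step 9
Reactants: 13 hydroxy ketone
Product: 14 2-Ar-2-oxoethyl acetate
Conditions: Ac2O (1.5 equiv), pyridine, DMAP (cat.), CH2Cl2, 0 °C to rt
Reagents that add atoms: acetic anhydride, CC(=O)OC(C)=O
Why: Acylation of a primary alcohol under nucleophilic catalysis; no other hydroxyl group is free.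

Step 10
Reactants: 14 acetoxy ketone
Product: 15 (Z)-1-Ar-ethene-1,2-diyl diacetate
Conditions: KN(SiMe3)2 (1.2 equiv), THF, −78 °C; then Ac2O (1.5 equiv), −78 to 0 °C
Reagents that add atoms: acetic anhydride, CC(=O)OC(C)=O
Why: O-Acetylation of a potassium enolate; the CH2 group between ketone and acetoxy group is by far the most acidic site, and the enolate should prefer the (Z) geometry, in which the acetoxy oxygen shares the cation and the twisted aryl group lies next to hydrogen. Low temperature and fast trapping keep the ester enolate out of play, and acyl migration between the two oxygens would lead to the same diacetate.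

Step 11
Reactants: 15 enediol diacetate
Product: 16 (2R,3R)-5,7-bis(methoxymethoxy)-2-[4-(methoxymethoxy)phenyl]-6-(2-methylbut-3-en-2-yl)-4-oxo-3,4-dihydro-2H-chromen-3-yl acetate
Conditions: DDQ (1.3 equiv), lithium (R)-3,3'-bis(2,4,6-triisopropylphenyl)-1,1'-binaphthalene-2,2'-diyl phosphate (20 mol%), 2,6-dichloropyridine (2 equiv), 4 Å MS, toluene–CH2Cl2, −40 °C
Reagents that add atoms: none
Why: Proposed new method: DDQ should abstract a hydride from the benzylic CH2 of 15, the one C–H bond flanked by an ether oxygen and a para-alkoxyphenyl ring, to give an (E)-aryloxocarbenium ion at C2 whose first counter-ion, the hydroquinone anion, is exchanged for the chiral phosphate with lithium as the shuttle (the role LiClO4 plays in achiral versions). C3 of the enediol diacetate adds to C2, and the resulting C4 acetoxycarbenium ion passes its acetyl group to the hydroquinone anion, which gives ketone 16 and frees the phosphate. The closest known reaction types are DDQ-mediated oxidative cyclisations of benzylic ethers onto tethered enol acetates and additions to oxocarbenium ions under chiral-anion control; neither has been shown for an aryl benzyl ether with an enediol diester, nor have the two been combined. Ring C closes in a 6-(enolendo)-endo-trig mode, with O1=C2 and C3=C4 both inside the new ring; because O1, C8a, C4a and C4 lie in the plane of ring A, the transition state is a half-chair and not a cyclohexane chair. C2 is the centre under catalyst control: the phosphate has to cover one face of the planar cation so that C3 bonds to the face that leads to (2R). C3 is set relative to C2, since in the half-chair the ring B aryl group and, with the (Z) enediol, the C3 acetoxy group both point outward and become equatorial, which is the 2,3-trans arrangement; this is also the more stable isomer, so a cis fraction from a boat-like approach can be corrected later by enolisation at C3 alone. Regioselectivity follows from the substrate, as attack through C4 would be a 5-endo closure to a cation without aryl stabilisation, and chemoselectivity follows from the quaternary allylic carbon (no allylic hydrogen), from MOM methylene groups that lack benzylic stabilisation, and from the acyloxy ketone that deactivates C2–H of the product.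

Step 12
Reactants: 16 flavanonol acetate
Product: 17 (2R,3R)-3-hydroxy-5,7-bis(methoxymethoxy)-2-[4-(methoxymethoxy)phenyl]-6-(2-methylbut-3-en-2-yl)-2,3-dihydro-4H-chromen-4-one
Conditions: K2CO3 (0.3 equiv), MeOH–THF, 0 °C, argon, short contact
Reagents that add atoms: none
Why: Base-catalysed transesterification; an acetate next to a ketone is an activated ester and should exchange quickly at 0 °C, while MOM ethers are inert. Any 2,3-cis isomer from step 11 can equilibrate here at C3 to the diequatorial trans compound, and with O4' still protected C2 cannot ionise.

Step 13
Reactants: 17 tris-MOM ether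
Product: 18 (2R,3R)-3,5,7-trihydroxy-2-(4-hydroxyphenyl)-6-(2-methylbut-3-en-2-yl)-2,3-dihydro-4H-chromen-4-one
Conditions: HCl (1.25 M in MeOH), 40 °C
Reagents that add atoms: none
Why: Acid-catalysed acetal exchange should remove the three MOM groups as dimethoxymethane. The dihydroflavonol core is stable to dilute acid, and the vinyl group should survive at 40 °C because its protonation would give a secondary cation next to a quaternary carbon.

## Compound list

1 | 2,4,6-trihydroxyacetophenone | CC(=O)c1c(O)cc(O)cc1O | starting material
2 | prenyl bromide (1-bromo-3-methylbut-2-ene) | CC(C)=CCBr | starting material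
3 | 1-[2,6-dihydroxy-4-(3-methylbut-2-en-1-yloxy)phenyl]ethanone | CC(=O)c1c(O)cc(OCC=C(C)C)cc1O | intermediate
4 | 1-[2,4,6-trihydroxy-3-(2-methylbut-3-en-2-yl)phenyl]ethanone | CC(=O)c1c(O)cc(O)c(C(C)(C)C=C)c1O | intermediate
5 | 1-[2,6-dihydroxy-4-(methoxymethoxy)-3-(2-methylbut-3-en-2-yl)phenyl]ethanone | CC(=O)c1c(O)cc(OCOC)c(C(C)(C)C=C)c1O | intermediate
6 | 4-hydroxybenzyl alcohol | OCc1ccc(O)cc1 | starting material
7 | [4-(methoxymethoxy)phenyl]methanol | COCOc1ccc(CO)cc1 | intermediate
8 | 1-(bromomethyl)-4-(methoxymethoxy)benzene | COCOc1ccc(CBr)cc1 | intermediate
9 | 1-[2-hydroxy-6-{[4-(methoxymethoxy)phenyl]methoxy}-4-(methoxymethoxy)-3-(2-methylbut-3-en-2-yl)phenyl]ethanone | CC(=O)c1c(OCc2ccc(OCOC)cc2)cc(OCOC)c(C(C)(C)C=C)c1O | intermediate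
10 | 1-[2-{[4-(methoxymethoxy)phenyl]methoxy}-4,6-bis(methoxymethoxy)-5-(2-methylbut-3-en-2-yl)phenyl]ethanone | CC(=O)c1c(OCc2ccc(OCOC)cc2)cc(OCOC)c(C(C)(C)C=C)c1OCOC | intermediate
11 | trimethyl[(1-Ar-ethenyl)oxy]silane | C=C(O[Si](C)(C)C)c1c(OCc2ccc(OCOC)cc2)cc(OCOC)c(C(C)(C)C=C)c1OCOC | intermediate
12 | 1-Ar-2-[(trimethylsilyl)oxy]ethanone | C[Si](C)(C)OCC(=O)c1c(OCc2ccc(OCOC)cc2)cc(OCOC)c(C(C)(C)C=C)c1OCOC | intermediate
13 | 1-Ar-2-hydroxyethanone | OCC(=O)c1c(OCc2ccc(OCOC)cc2)cc(OCOC)c(C(C)(C)C=C)c1OCOC | intermediate
14 | 2-Ar-2-oxoethyl acetate | CC(=O)OCC(=O)c1c(OCc2ccc(OCOC)cc2)cc(OCOC)c(C(C)(C)C=C)c1OCOC | intermediate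
15 | (Z)-1-Ar-ethene-1,2-diyl diacetate | C=CC(C)(C)c1c(OCOC)cc(OCc2ccc(OCOC)cc2)c(/C(OC(C)=O)=C/OC(C)=O)c1OCOC | intermediate
16 | (2R,3R)-5,7-bis(methoxymethoxy)-2-[4-(methoxymethoxy)phenyl]-6-(2-methylbut-3-en-2-yl)-4-oxo-3,4-dihydro-2H-chromen-3-yl acetate | C=CC(C)(C)c1c(OCOC)cc2c(c1OCOC)C(=O)[C@H](OC(C)=O)[C@@H](c1ccc(OCOC)cc1)O2 | intermediate
17 | (2R,3R)-3-hydroxy-5,7-bis(methoxymethoxy)-2-[4-(methoxymethoxy)phenyl]-6-(2-methylbut-3-en-2-yl)-2,3-dihydro-4H-chromen-4-one | C=CC(C)(C)c1c(OCOC)cc2c(c1OCOC)C(=O)[C@H](O)[C@@H](c1ccc(OCOC)cc1)O2 | intermediate
18 | (2R,3R)-3,5,7-trihydroxy-2-(4-hydroxyphenyl)-6-(2-methylbut-3-en-2-yl)-2,3-dihydro-4H-chromen-4-one | C=CC(C)(C)c1c(O)cc2c(c1O)C(=O)[C@H](O)[C@@H](c1ccc(O)cc1)O2 | target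

## Step count and least certain steps

Total step count: 13. Longest linear sequence: 11 steps (steps 1, 2, 3, 6, 7, 8, 9, 10, 11, 12, 13 from ketone 1); bromide 8 is made in a two-step branch (steps 4 and 5).

**Step 11 (key step).** Three things are most likely to go wrong:
- Ring closure inside the achiral hydroquinonate ion pair before the phosphate has taken over, which would mean poor facial selectivity at C2.
- Capture of the cation by traces of water, with loss of the benzyl group from O1.
- Further dehydrogenation of the product towards the flavonol.

The fallback uses known chemistry. It sets out from methyl ketone 10 and returns at 17. Alcohol 7 is oxidised with MnO2 to 4-(methoxymethoxy)benzaldehyde F1, which is condensed with 10 (KOH, EtOH; Claisen–Schmidt condensation) to the (E)-chalcone F2. Julia–Colonna epoxidation (poly-L-leucine, urea–H2O2, DBU, THF) should give the (2R,3S)-epoxy ketone F3, by analogy with simple chalcones. DDQ in wet, buffered CH2Cl2 then removes the 4-alkoxybenzyl group from O1, with water as the intended trap, to give the epoxy phenol F4. Mild acid (pyridinium tosylate, CH2Cl2) lets the phenol open the oxirane at its benzylic carbon with inversion in a 6-endo closure, which leads to 17 with C2 and C3 both R. The step count is unchanged, and the selectivity then rests on the peptide catalyst accepting a chalcone with two ortho substituents.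

**Step 2.** If the chelating hydroxy ketone sequesters the lanthanide catalyst and higher temperatures are needed, the flanking phenols may add to the new vinyl group, or the product may rearrange further. The fallback sets out from 3 and returns at 4. The rearrangement is run thermally in N,N-diethylaniline at about 185 °C in the presence of butanoic anhydride. The anhydride esterifies each phenol as it becomes free and gives 2-acetyl-4-(2-methylbut-3-en-2-yl)benzene-1,3,5-triyl tributanoate F5. Methanolysis (K2CO3, MeOH) then returns triphenol 4.

**Step 6.** The two chelated phenols may not be discriminated well enough, or alkylation may go on to the dibenzyl ether; either would spoil the assignment of O1. The fallback sets out from 5 and returns at 10, bypassing 9. A bulkier electrophile is used to amplify the steric difference. TBSCl and imidazole in DMF should silylate only the unhindered phenol and give 1-[6-{[tert-butyl(dimethyl)silyl]oxy}-2-hydroxy-4-(methoxymethoxy)-3-(2-methylbut-3-en-2-yl)phenyl]ethanone F6. MOM protection of the hindered phenol (NaH, MOMCl) gives 1-[2-{[tert-butyl(dimethyl)silyl]oxy}-4,6-bis(methoxymethoxy)-5-(2-methylbut-3-en-2-yl)phenyl]ethanone F7. TBAF frees 1-[6-hydroxy-2,4-bis(methoxymethoxy)-3-(2-methylbut-3-en-2-yl)phenyl]ethanone F8. Its single phenol is then alkylated with 8 (K2CO3, DMF) to give 10.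

**Step 12.** Under base, the C3 enolate may expel O1 and open ring C, which would erode the configuration at C2; ring contraction or aerial dehydrogenation to the flavonol are further risks. The fallback is an all-acid end game that sets out from 16 and arrives at 18, bypassing 17. HCl in MeOH at 40–50 °C first removes the MOM groups to give (2R,3R)-5,7-dihydroxy-2-(4-hydroxyphenyl)-6-(2-methylbut-3-en-2-yl)-4-oxo-3,4-dihydro-2H-chromen-3-yl acetate F9. On longer reaction the acid transesterifies the acetate, so 18 is reached in one flask without any base.

## Further compounds

F1 | step 11 | 4-(methoxymethoxy)benzaldehyde | COCOc1ccc(C=O)cc1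
F2 | step 11 | (E)-1-[2-{[4-(methoxymethoxy)phenyl]methoxy}-4,6-bis(methoxymethoxy)-5-(2-methylbut-3-en-2-yl)phenyl]-3-[4-(methoxymethoxy)phenyl]prop-2-en-1-one | C=CC(C)(C)c1c(OCOC)cc(OCc2ccc(OCOC)cc2)c(C(=O)/C=C/c2ccc(OCOC)cc2)c1OCOC
F3 | step 11 | [2-{[4-(methoxymethoxy)phenyl]methoxy}-4,6-bis(methoxymethoxy)-5-(2-methylbut-3-en-2-yl)phenyl]{(2R,3S)-3-[4-(methoxymethoxy)phenyl]oxiran-2-yl}methanone | C=CC(C)(C)c1c(OCOC)cc(OCc2ccc(OCOC)cc2)c(C(=O)[C@@H]2O[C@H]2c2ccc(OCOC)cc2)c1OCOC
F4 | step 11 | [6-hydroxy-2,4-bis(methoxymethoxy)-3-(2-methylbut-3-en-2-yl)phenyl]{(2R,3S)-3-[4-(methoxymethoxy)phenyl]oxiran-2-yl}methanone | C=CC(C)(C)c1c(OCOC)cc(O)c(C(=O)[C@@H]2O[C@H]2c2ccc(OCOC)cc2)c1OCOC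
F5 | step 2 | 2-acetyl-4-(2-methylbut-3-en-2-yl)benzene-1,3,5-triyl tributanoate | CCCC(=O)Oc1cc(OC(=O)CCC)c(C(C)(C)C=C)c(OC(=O)CCC)c1C(C)=O
F6 | step 6 | 1-[6-{[tert-butyl(dimethyl)silyl]oxy}-2-hydroxy-4-(methoxymethoxy)-3-(2-methylbut-3-en-2-yl)phenyl]ethanone | CC(=O)c1c(O[Si](C)(C)C(C)(C)C)cc(OCOC)c(C(C)(C)C=C)c1O
F7 | step 6 | 1-[2-{[tert-butyl(dimethyl)silyl]oxy}-4,6-bis(methoxymethoxy)-5-(2-methylbut-3-en-2-yl)phenyl]ethanone | CC(=O)c1c(O[Si](C)(C)C(C)(C)C)cc(OCOC)c(C(C)(C)C=C)c1OCOC
F8 | step 6 | 1-[6-hydroxy-2,4-bis(methoxymethoxy)-3-(2-methylbut-3-en-2-yl)phenyl]ethanone | CC(=O)c1c(O)cc(OCOC)c(C(C)(C)C=C)c1OCOC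
F9 | step 12 | (2R,3R)-5,7-dihydroxy-2-(4-hydroxyphenyl)-6-(2-methylbut-3-en-2-yl)-4-oxo-3,4-dihydro-2H-chromen-3-yl acetate | C=CC(C)(C)c1c(O)cc2c(c1O)C(=O)[C@H](OC(C)=O)[C@@H](c1ccc(O)cc1)O2
A1 | alternative 1 | 5-(allyloxy)-3-(methoxymethoxy)-2-(2-methylbut-3-en-2-yl)phenol | C=CC(C)(C)c1c(O)cc(OCC=C)cc1OCOC
A2 | alternative 1 | tert-butyl 2-acetyl-5-(allyloxy)-3-(methoxymethoxy)phenyl carbonate | CC(=O)c1c(OC(=O)OC(C)(C)C)cc(OCC=C)cc1OCOC
A3 | alternative 2 | (2R,3R)-3-[(tert-butyldimethylsilyl)oxy]-2-{4-[(tert-butyldimethylsilyl)oxy]phenyl}-5,7-dihydroxy-6-(2-methylbut-3-en-2-yl)-2,3-dihydro-4H-chromen-4-one | C=CC(C)(C)c1c(O)cc2c(c1O)C(=O)[C@H](O[Si](C)(C)C(C)(C)C)[C@@H](c1ccc(O[Si](C)(C)C(C)(C)C)cc1)O2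
A4 | alternative 2 | methyl 4-[(2R,3R)-3-[(tert-butyldimethylsilyl)oxy]-2-{4-[(tert-butyldimethylsilyl)oxy]phenyl}-4-oxo-3,4-dihydro-2H-pyran-6-yl]-2-(2-methylbut-3-en-2-yl)-3-oxobutanoate | COC(=O)C(C(C)(C)C=C)C(=O)CC1=CC(=O)[C@H](O[Si](C)(C)C(C)(C)C)[C@@H](c2ccc(O[Si](C)(C)C(C)(C)C)cc2)O1
A5 | alternative 3 | (2R,3R)-3-hydroxy-5,7-bis(methoxymethoxy)-2-[4-(methoxymethoxy)phenyl]-6-(2-methylbut-3-en-2-yl)-2,3-dihydro-4H-chromen-4-one | C=CC(C)(C)c1c(OCOC)cc2c(c1OCOC)C(=O)[C@H](O)[C@@H](c1ccc(OCOC)cc1)O2
A6 | alternative 3 | 2-{1-[4-(methoxymethoxy)phenyl]-2-oxoethoxy}-4,6-bis(methoxymethoxy)-5-(2-methylbut-3-en-2-yl)benzaldehyde | C=CC(C)(C)c1c(OCOC)cc(OC(C=O)c2ccc(OCOC)cc2)c(C=O)c1OCOC
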